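**Plan**

- Numbering (briarane): C1 (quaternary, Me-15), C2 (O-butanoyl), C3, C4, C5 (Me-16)=C6, C7 (lactone O), C8, C9, C10, C11 (Me-20)/C12 epoxide, C13, C14 (OAc); butenolide C8=C17 (Me-18), C19=O.
- Retrosynthetic cuts, in order: lactone bonds O–C7 and C19–C17 (giving CO2 and the macrocyclic alkylidenecyclopropane 28); C5=C6 (ring-closing metathesis); cyclopropane bonds C7–C17/C8–C17 (ethylidene transfer to an allene); C9–C10 ([2,3]-Wittig); C2–C3 (Grignard); C1–C15 and C1–C2 (enolate alkylations of (R)-carvone).
- Forward order: the six-membered ring is bought as (R)-carvone and substituted; the chains on C10 and C1 are grown; then the cyclopropane, then the ten-membered ring (step 22), and the butenolide last (step 23 gives the target).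
- Enabling feature: in 28 the strained C7–C8–C17 cyclopropane carries an exocyclic C8=C9 double bond and, on C7, the C5=C6 vinyl group, so heterolysis of C7–C17 gives at once an allyl cation (C5–C6–C7, held on palladium) and an allyl anion (C17–C8–C9); CO2 bridges the two.
- Stereochemistry: C14 comes from carvone; C1 by alkylation anti to C14; C12 (Wharton) relays to C10 ([2,3]) and to the epoxide (OH-directed); C9 (Wittig transition state) relays to the allene axis (Myers), to C7 of the cyclopropane (carbenoid anti to C10) and to C7 of the lactone (double inversion); C2 by CBS reduction; (Z)-C5=C6 by the ring.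

Key step: step 23

**Route**

Step 1
Reactants: 1 (R)-(−)-carvone; 2 chloromethyl 4-methoxybenzyl ether
Product: 3 trans-6-[(4-methoxybenzyloxy)methyl]carvone
Conditions: LiN(iPr)2, THF, −78 °C; then 2, −78 → −30 °C
Reagents that add atoms: none
Why: Kinetic α′-enolate alkylation of carvone should place the CH2OPMB group (future C2) on C1 trans to the neighbouring isopropenyl group, a configuration that is of no consequence because C1 is re-enolised in step 2.

Step 2
Reactants: 3 trans-6-[(4-methoxybenzyloxy)methyl]carvone
Product: 4 6-methyl-6-[(4-methoxybenzyloxy)methyl]carvone (C15 methyl trans, CH2OPMB cis to the isopropenyl group)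
Conditions: LiN(iPr)2, THF, −78 °C; MeI, DMPU, −78 → 0 °C
Reagents that add atoms: iodomethane, CI
Why: Second enolate alkylation (quaternisation) in which iodomethane should attack the enolate face opposite the isopropenyl group on C14, so that C15 ends up trans and the C2 arm cis to the C14 substituent as in the target.

Step 3
Reactants: 4 6-methyl-6-[(4-methoxybenzyloxy)methyl]carvone
Product: 5 C11,C12-epoxy ketone (epoxide trans to isopropenyl)
Conditions: H2O2 (30% aq), NaOH, MeOH, 0 °C
Reagents that add atoms: hydrogen peroxide, OO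
Why: Weitz–Scheffer nucleophilic epoxidation of the enone, in which hydroperoxide should add axially to C12 anti to the C14 isopropenyl group (the sense known for carvone), giving the epoxide cis to the C15 methyl.

Step 4
Reactants: 5 C11,C12-epoxy ketone
Product: 6 allylic alcohol (C10=C11, C12–OH cis to C15 methyl)
Conditions: N2H4·H2O, AcOH (cat.), MeOH, 0 → 23 °C
Reagents that add atoms: none
Why: Wharton transposition, in which the epoxy hydrazone loses dinitrogen to give the transposed allylic alcohol with the C12–O bond, and hence its configuration, carried over unchanged from the epoxide.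

Step 5
Reactants: 6 allylic alcohol; 7 propargyl bromide
Product: 8 C12 O-propargyl ether
Conditions: NaH, Bu4NI (cat.), THF/DMF, 0 → 23 °C
Reagents that add atoms: none
Why: Williamson ether synthesis of the secondary allylic alkoxide with a reactive propargylic bromide, which touches no stereocentre.

Step 6
Reactants: 8 C12 O-propargyl ether
Product: 10 (9S)-diol with the C10–C9(OH)–C8≡C7–C6H2OH chain and C11=C12 alkene, via dilithium alkoxide-acetylide 9 (not isolated)
Conditions: n-BuLi (2.5 equiv), THF, −78 → −30 °C; then (CH2O)n, −30 → 23 °C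
Reagents that add atoms: formaldehyde (as paraformaldehyde), C=O
Why: [2,3]-Wittig rearrangement of the propargyl ether dianion followed by acetylide hydroxymethylation, in which the C9–C10 bond should form suprafacially on the ring face that carried the C12 oxygen (C9 cis to C15, C10–H cis to the C2 arm) and the alkynyl group should sit exo in the five-membered envelope transition state, away from the C15 methyl, to give 9S.

Step 7
Reactants: 10 (9S)-diol
Product: 11 C6 O-TBS ether (C9–OH free)
Conditions: TBSCl (1.05 equiv), imidazole, CH2Cl2, −20 °C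
Reagents that add atoms: tert-butyldimethylsilyl chloride, CC(C)(C)[Si](C)(C)Cl
Why: Selective silylation of the primary over the hindered secondary propargylic alcohol on steric grounds.

Step 8
Reactants: 11 C6 O-TBS ether
Product: 12 C11,C12-epoxide (oxygen cis to the C9 chain and to C15)
Conditions: VO(acac)2 (5 mol %), t-BuOOH (decane), CH2Cl2, 0 → 23 °C
Reagents that add atoms: tert-butyl hydroperoxide, CC(C)(C)OO
Why: Hydroxyl-directed vanadium-catalysed epoxidation of a homoallylic alcohol, which should deliver oxygen to the face of C11=C12 that carries the C9 carbinol chain (the target configuration) and leave the isopropenyl group and the alkyne untouched.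

Step 9
Reactants: 12 C11,C12-epoxide
Product: 13 C14 methyl ketone
Conditions: O3, CH2Cl2/MeOH, −78 °C; then Me2S, −78 → 23 °C
Reagents that add atoms: ozone, [O-][O+]=O
Why: Ozonolysis of the only alkene left (the isopropenyl group), which should be much faster than attack on the alkyne or the anisyl ring and leaves C14 untouched.

Step 10
Reactants: 13 C14 methyl ketone
Product: 14 C14 acetate
Conditions: m-CPBA, Na2HPO4, CH2Cl2, 23 °C
Reagents that add atoms: 3-chloroperoxybenzoic acid, OOC(=O)c1cccc(Cl)c1
Why: Baeyer–Villiger oxidation in which the secondary ring carbon C14 should migrate in preference to methyl with retention, converting the carvone stereocentre directly into the C14 acetate of the target.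

Step 11
Reactants: 14 C14 acetate
Product: 15 (aS)-allene C9=C8=C7
Conditions: PPh3, DEAD, THF, −15 °C; 2-nitrobenzenesulfonylhydrazide, −15 → 23 °C
Reagents that add atoms: none
Why: Myers allene synthesis (Mitsunobu displacement with inversion at C9, loss of sulfinic acid, then sigmatropic loss of dinitrogen with hydrogen delivered to C7 syn to the departing nitrogen), a stereospecific transfer of the C9 configuration to the allene axis.

Step 12
Reactants: 15 (aS)-allene
Product: 16 primary alcohol at C2
Conditions: DDQ, CH2Cl2/pH 7 buffer, 0 °C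
Reagents that add atoms: none
Why: Oxidative cleavage of the 4-methoxybenzyl ether by DDQ, which should spare the allene, the epoxide, the silyl ether and the acetate.

Step 13
Reactants: 16 primary alcohol at C2
Product: 17 C2 aldehyde
Conditions: Dess–Martin periodinane, NaHCO3, CH2Cl2, 0 → 23 °C
Reagents that add atoms: none
Why: Dess–Martin oxidation of the neopentyl alcohol to a non-enolisable aldehyde under buffered, non-acidic conditions.

Step 14
Reactants: 17 C2 aldehyde; 18 4-bromo-2-methylbut-1-ene
Product: 20 C2 carbinol (both C2 epimers), via Grignard reagent 19 (not isolated)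
Conditions: 18, Mg, THF, 23 °C; then 17, THF, −78 °C
Reagents that add atoms: none
Why: Grignard addition to the aldehyde, which at −78 °C should outpace attack on the hindered acetate and installs C3–C5 with the C5 methyl and the alkene needed for ring closure.

Step 15
Reactants: 20 C2 carbinol
Product: 21 C2 ketone
Conditions: Dess–Martin periodinane, NaHCO3, CH2Cl2, 23 °C
Reagents that add atoms: none
Why: Dess–Martin oxidation merges the two C2 epimers into one ketone.

Step 16
Reactants: 21 C2 ketone
Product: 22 (2S)-alcohol
Conditions: (R)-2-methyl-CBS-oxazaborolidine (0.5 equiv), catecholborane, toluene, −78 °C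
Reagents that add atoms: none
Why: Corey–Bakshi–Shibata reduction of a ketone flanked by a quaternary carbon (large) and a CH2 group (small), for which the (R)-catalyst should give 2S, with catecholborane at −78 °C leaving allene, alkene and esters alone.

Step 17
Reactants: 22 (2S)-alcohol
Product: 23 (2S)-butanoate
Conditions: butanoyl chloride, pyridine, DMAP (cat.), CH2Cl2, 0 → 35 °C
Reagents that add atoms: butanoyl chloride, CCCC(=O)Cl
Why: DMAP-catalysed acylation of the hindered secondary alcohol with retention at C2.

Step 18
Reactants: 23 (2S)-butanoate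
Product: 24 α-allenic alcohol (C6–OH)
Conditions: HF·pyridine, pyridine, THF, 0 °C
Reagents that add atoms: none
Why: Fluoride cleavage of the primary silyl ether, buffered with pyridine to spare the epoxide and the two esters.

Step 19
Reactants: 24 α-allenic alcohol
Product: 25 alkylidenecyclopropane carbinol (cyclopropane C7–C8–C17, exocyclic (Z)-C8=C9, 7S)
Conditions: Et2Zn, CH3CHI2, CH2Cl2, −40 → 0 °C
Reagents that add atoms: 1,1-diiodoethane, CC(I)I
Why: Hydroxyl-directed Simmons–Smith cyclopropanation (Furukawa conditions, ethylidene carbenoid) of the proximal allene bond C7=C8, in which the carbenoid should add to the π face anti to the C10 substituent that the allene axis holds over it, so that the axis sets C7, with the C17 methyl expected trans to CH2OH and C10 left cis to C7 across C8=C9.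

Step 20
Reactants: 25 alkylidenecyclopropane carbinol
Product: 26 cyclopropanecarbaldehyde
Conditions: Dess–Martin periodinane, NaHCO3, CH2Cl2, 0 °C
Reagents that add atoms: none
Why: Dess–Martin oxidation under non-acidic conditions, chosen to avoid cyclopropylcarbinyl cation rearrangement.

Step 21
Reactants: 26 cyclopropanecarbaldehyde
Product: 27 diene (vinyl group on C7, isopropenyl terminus at C5)
Conditions: Ph3PCH3Br, KN(SiMe3)2, THF, −78 → 0 °C
Reagents that add atoms: methyltriphenylphosphonium bromide, C[P+](c1ccccc1)(c1ccccc1)c1ccccc1.[Br-]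
Why: Wittig methylenation of the aldehyde, which should react far faster than the two esters and keeps C7 intact.

Step 22
Reactants: 27 diene
Product: 28 macrocyclic vinyl-alkylidenecyclopropane (ten-membered ring C1–C10, (5Z)-alkene)
Conditions: second-generation Grubbs catalyst RuCl2(=CHPh)(H2IMes)(PCy3) (10 mol %), toluene (1 mM), 45 °C
Reagents that add atoms: none
Why: Ring-closing metathesis in which ruthenium should load on the monosubstituted vinyl group and close onto the 1,1-disubstituted C5 alkene, the ten-membered ring allowing only the Z trisubstituted alkene while the cis C8=C9 unit and the fused cyclopropane pre-bend the chain.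

Step 23
Reactants: 28 macrocyclic vinyl-alkylidenecyclopropane
Product: 30 target (CNP0220791.1), via β-alkylidene lactone 29 (not isolated)
Conditions: Pd2(dba)3·CHCl3 (2.5 mol %), PPh3 (10 mol %), CO2 (10 atm), DMF, 50 °C; then Et3N, 23 °C
Reagents that add atoms: carbon dioxide, O=C=O
Why: Proposed new method: zerovalent palladium should coordinate the C5=C6 vinyl group and open the strained C7–C17 bond in an SN2′-type oxidative addition (inversion at C7), giving a zwitterion with palladium on the C5–C6–C7 allyl unit and the negative charge spread over the C17–C8–C9 allyl unit; the less hindered terminus C17 then attacks CO2 (C19–C17 bond), the carboxylate closes onto C7 (O–C7 bond), and Et3N moves the C8=C9 double bond into conjugation (29 → 30). The closest known reaction types are the palladium-catalysed coupling of alkylidenecyclopropanes with CO2 to give 2(5H)-furanones and the palladium-catalysed formal [3+2] cycloadditions of vinylcyclopropanes and trimethylenemethane donors with heterocumulenes, neither shown on a ring-fused, fully substituted cyclopropane nor with transfer of configuration. The five-membered lactone closes by a 5-exo, outer-sphere O-allylation anti to palladium, and the ten-membered ring is not touched. The one new stereocentre, C7, should form with net retention (two inversions), so the cyclopropane configuration from step 19 becomes 7R, and the Z geometry of C5=C6 is held because the allyl unit cannot turn over inside the ten-membered ring. The step needs carboxylation at C17 and not at C9 or C7, and C–O closure at C7 and not at C5: C9 is shielded by the branched C10 and quaternary C1, palladium sits from the start on the C5–C7 allyl unit so that C7 is the electrophilic site, closure at C5 would need a seven-membered ring, and the tetrasubstituted conjugated butenolide is the thermodynamic sink.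

**Compound list**

1 | (R)-(−)-carvone, (5R)-2-methyl-5-(prop-1-en-2-yl)cyclohex-2-en-1-one | CC1=CC[C@H](CC1=O)C(C)=C | starting material
2 | chloromethyl 4-methoxybenzyl ether | COc1ccc(COCCl)cc1 | starting material
3 | 6-[(4-methoxybenzyloxy)methyl]carvone, CH2OPMB trans to the isopropenyl group | COc1ccc(COC[C@@H]2C(=O)C(C)=CC[C@H]2C(C)=C)cc1 | intermediate
4 | 6-methyl-6-[(4-methoxybenzyloxy)methyl]carvone; at quaternary C1 the methyl (C15) is trans and CH2OPMB (C2) cis to the isopropenyl group on C14 | COc1ccc(COC[C@@]2(C)C(=O)C(C)=CC[C@H]2C(C)=C)cc1 | intermediate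
5 | C11,C12-epoxy ketone of 4, epoxide oxygen trans to isopropenyl and cis to the C15 methyl | COc1ccc(COC[C@@]2(C)C(=O)[C@]3(C)O[C@@H]3C[C@H]2C(C)=C)cc1 | intermediate
6 | allylic alcohol with C10=C11 and the C12 hydroxyl cis to the C15 methyl, trans to isopropenyl | COc1ccc(COC[C@@]2(C)C=C(C)[C@H](O)C[C@H]2C(C)=C)cc1 | intermediate
7 | propargyl bromide (3-bromoprop-1-yne) | C#CCBr | starting material
8 | C12 O-propargyl ether of 6 | COc1ccc(COC[C@@]2(C)C=C(C)[C@H](OCC#C)C[C@H]2C(C)=C)cc1 | intermediate
9 | dilithium salt (C9 alkoxide and terminal acetylide) of the (9S) [2,3]-Wittig product | COc1ccc(COC[C@@]2(C)[C@H]([C@H](O[Li])C#C[Li])C(C)=CC[C@H]2C(C)=C)cc1 | intermediate (not isolated)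
10 | (9S)-diol: C10 bears CH(OH)–C≡C–CH2OH (C9 to C6) cis to the C15 methyl, C10–H cis to the C2 arm, C11=C12 alkene | COc1ccc(COC[C@@]2(C)[C@H]([C@H](O)C#CCO)C(C)=CC[C@H]2C(C)=C)cc1 | intermediate
11 | C6 O-tert-butyldimethylsilyl ether of 10, C9 hydroxyl free | COc1ccc(COC[C@@]2(C)[C@H]([C@H](O)C#CCO[Si](C)(C)C(C)(C)C)C(C)=CC[C@H]2C(C)=C)cc1 | intermediate
12 | C11,C12-epoxide of 11, oxygen cis to the C9 chain and the C15 methyl (configuration of the target) | COc1ccc(COC[C@@]2(C)[C@H]([C@H](O)C#CCO[Si](C)(C)C(C)(C)C)[C@]3(C)O[C@@H]3C[C@H]2C(C)=C)cc1 | intermediate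
13 | methyl ketone: acetyl on C14 in place of isopropenyl | COc1ccc(COC[C@@]2(C)[C@H]([C@H](O)C#CCO[Si](C)(C)C(C)(C)C)[C@]3(C)O[C@@H]3C[C@H]2C(C)=O)cc1 | intermediate
14 | C14 acetate (configuration of the target), C9 propargylic alcohol | COc1ccc(COC[C@@]2(C)[C@H]([C@H](O)C#CCO[Si](C)(C)C(C)(C)C)[C@]3(C)O[C@@H]3C[C@H]2OC(C)=O)cc1 | intermediate
15 | (aS)-allene: C10–CH=C=CH–CH2OTBS (C9=C8=C7, C6) | COc1ccc(COC[C@@]2(C)[C@H](C([H])=[C@@]=C([H])CO[Si](C)(C)C(C)(C)C)[C@]3(C)O[C@@H]3C[C@H]2OC(C)=O)cc1 | intermediate
16 | primary alcohol (CH2OH on C1) after removal of the 4-methoxybenzyl group | OC[C@@]1(C)[C@H](C([H])=[C@@]=C([H])CO[Si](C)(C)C(C)(C)C)[C@]2(C)O[C@@H]2C[C@H]1OC(C)=O | intermediate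
17 | C2 aldehyde | O=C[C@@]1(C)[C@H](C([H])=[C@@]=C([H])CO[Si](C)(C)C(C)(C)C)[C@]2(C)O[C@@H]2C[C@H]1OC(C)=O | intermediate
18 | 4-bromo-2-methylbut-1-ene | C=C(C)CCBr | starting material
19 | 3-methylbut-3-enylmagnesium bromide | C=C(C)CC[Mg]Br | intermediate (not isolated)
20 | C2 carbinol with the C3–C5 chain, both C2 epimers | C=C(C)CCC(O)[C@@]1(C)[C@H](C([H])=[C@@]=C([H])CO[Si](C)(C)C(C)(C)C)[C@]2(C)O[C@@H]2C[C@H]1OC(C)=O | intermediate
21 | C2 ketone | C=C(C)CCC(=O)[C@@]1(C)[C@H](C([H])=[C@@]=C([H])CO[Si](C)(C)C(C)(C)C)[C@]2(C)O[C@@H]2C[C@H]1OC(C)=O | intermediate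
22 | (2S)-alcohol | C=C(C)CC[C@H](O)[C@@]1(C)[C@H](C([H])=[C@@]=C([H])CO[Si](C)(C)C(C)(C)C)[C@]2(C)O[C@@H]2C[C@H]1OC(C)=O | intermediate
23 | (2S)-butanoate | C=C(C)CC[C@H](OC(=O)CCC)[C@@]1(C)[C@H](C([H])=[C@@]=C([H])CO[Si](C)(C)C(C)(C)C)[C@]2(C)O[C@@H]2C[C@H]1OC(C)=O | intermediate
24 | α-allenic alcohol (C6–OH), (aS)-allene | C=C(C)CC[C@H](OC(=O)CCC)[C@@]1(C)[C@H](C([H])=[C@@]=C([H])CO)[C@]2(C)O[C@@H]2C[C@H]1OC(C)=O | intermediate
25 | alkylidenecyclopropane carbinol: cyclopropane C7–C8–C17, exocyclic (Z)-C8=C9 (C10 cis to C7), (7S)-CH2OH on C7, C17 methyl trans to CH2OH | C=C(C)CC[C@H](OC(=O)CCC)[C@@]1(C)[C@H](/C=C3\[C@@H](CO)[C@@H]3C)[C@]2(C)O[C@@H]2C[C@H]1OC(C)=O | intermediate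
26 | cyclopropanecarbaldehyde (C6 aldehyde on C7) | C=C(C)CC[C@H](OC(=O)CCC)[C@@]1(C)[C@H](/C=C3\[C@@H](C=O)[C@@H]3C)[C@]2(C)O[C@@H]2C[C@H]1OC(C)=O | intermediate
27 | diene: vinyl group on C7 and 2-methylallyl-type terminus at C5 | C=C(C)CC[C@H](OC(=O)CCC)[C@@]1(C)[C@H](/C=C3\[C@@H](C=C)[C@@H]3C)[C@]2(C)O[C@@H]2C[C@H]1OC(C)=O | intermediate
28 | macrocyclic vinyl-alkylidenecyclopropane: ten-membered ring C1–C10 with (5Z)-alkene, cyclopropane C7–C8–C17 fused at C7–C8, C8=C9 exocyclic to the cyclopropane, trans-fused to the epoxycyclohexane | CCCC(=O)O[C@H]1CC/C(C)=C\[C@H]2[C@H](C)/C2=C/[C@@H]2[C@]3(C)O[C@@H]3C[C@@H](OC(C)=O)[C@@]12C | intermediate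
29 | β-alkylidene-γ-lactone (O–C7, C19–C17, C8=C9; either C17 epimer) | CCCC(=O)O[C@H]1CC/C(C)=C\[C@H]2OC(=O)C(C)/C2=C/[C@@H]2[C@]3(C)O[C@@H]3C[C@@H](OC(C)=O)[C@@]12C | intermediate (not isolated)
30 | CNP0220791.1, (1R,2S,5Z,7R,10S,11S,12R,14R)-14-acetoxy-2-butanoyloxy-11,12-epoxybriara-5,8(17)-dien-19,7-olide (briarane numbering) | CCCC(=O)O[C@H]1CC/C(C)=C\[C@H]2OC(=O)C(C)=C2C[C@@H]2[C@]3(C)O[C@@H]3C[C@@H](OC(C)=O)[C@@]12C | target

**Step count and risks**

Total step count: 23. Longest linear sequence: 23 steps (1 → 30).

Steps most likely to fail: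

1. Step 23 (proposed annulation with CO2). What may go wrong: the palladium may migrate between the two allyl units before CO2 is captured, so that carboxylation occurs at C9 or C7; the carboxylate may close at the wrong allyl terminus; the allyl–palladium species may undergo β-hydride loss to trienes; or π–σ–π isomerisation may erase the C7 configuration. Fallback with known chemistry, setting out from 24 and returning at 29 (and from there to 30 with Et3N): Dess–Martin oxidation of 24 gives the 2,3-allenal F1. A Corey–Chaykovsky-type Michael-initiated ring closure on this electron-poor allene with the ester-stabilised ylide made from [1-(2,2,2-trichloroethoxycarbonyl)ethyl]dimethylsulfonium bromide F2 (from 2,2,2-trichloroethyl 2-bromopropanoate and Me2S) and K2CO3 should add C17, which already carries C19 as an ester, to C8 on the face anti to C10 and close onto C7, giving the alkylidenecyclopropane aldehyde ester F3. Wittig methylenation gives the diene ester F4, and ring-closing metathesis as in step 22 gives the macrocyclic ester F5. Zinc in buffered AcOH/THF removes the trichloroethyl group to give the vinylcyclopropanecarboxylic acid F6. Pd(PPh3)4 in THF then ionises this acceptor-substituted vinylcyclopropane, and the carboxylate O-alkylates the allyl terminus C7 (Tsuji–Trost lactonisation), delivering 29. In this variant the carbonyl carbon comes from the ylide and not from CO2.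

2. Step 22 (ring-closing metathesis). What may go wrong: oligomerisation may outrun the slow closure of a ten-membered ring onto a 1,1-disubstituted alkene; the catalyst may be consumed by the strained alkylidenecyclopropane; or the vinyl-alkylidenecyclopropane may rearrange thermally. Fallback by inverting the order of the last two ring formations, setting out from 27 and returning at 30: the annulation of step 23 (same conditions, the same proposed method) is run on open-chain 27 to give the β-alkylidene lactone F7 and, after Et3N, the open-chain γ-vinyl butenolide F8. The ten-membered ring is then closed by metathesis with the second-generation Grubbs catalyst on F8, which no longer contains the strained alkylidenecyclopropane or a vinylcyclopropane.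

3. Step 11 (Myers allene synthesis). What may go wrong: Mitsunobu activation of the hindered secondary propargylic alcohol next to the branched C10 may be slow, leading to elimination or to loss of the stereospecific transfer of configuration from C9 to the allene axis. Fallback, setting out from 14 and returning at 15: methyl chloroformate and pyridine give the propargylic methyl carbonate F9. Pd2(dba)3·CHCl3, PBu3 and HCO2NH4 in THF should then give the same (aS)-allene 15 by anti SN2′ attack of zerovalent palladium and hydride transfer from the palladium formate with retention.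

Further compounds
F1 | step 23 | 2,3-allenal (C6 aldehyde on the (aS)-allene) | C=C(C)CC[C@H](OC(=O)CCC)[C@@]1(C)[C@H](C([H])=[C@@]=C([H])C=O)[C@]2(C)O[C@@H]2C[C@H]1OC(C)=O
F2 | step 23 | [1-(2,2,2-trichloroethoxycarbonyl)ethyl]dimethylsulfonium bromide | C[S+](C)C(C)C(=O)OCC(Cl)(Cl)Cl.[Br-]
F3 | step 23 | alkylidenecyclopropane with C7 aldehyde and C17 methyl/trichloroethyl ester (either C17 configuration) | C=C(C)CC[C@H](OC(=O)CCC)[C@@]1(C)[C@H](/C=C3\[C@@H](C=O)C3(C)C(=O)OCC(Cl)(Cl)Cl)[C@]2(C)O[C@@H]2C[C@H]1OC(C)=O
F4 | step 23 | diene ester (vinyl on C7) | C=C(C)CC[C@H](OC(=O)CCC)[C@@]1(C)[C@H](/C=C3\[C@@H](C=C)C3(C)C(=O)OCC(Cl)(Cl)Cl)[C@]2(C)O[C@@H]2C[C@H]1OC(C)=O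
F5 | step 23 | macrocyclic vinylcyclopropane trichloroethyl ester | CCCC(=O)O[C@H]1CC/C(C)=C\[C@H]2C(C)(C(=O)OCC(Cl)(Cl)Cl)/C2=C/[C@@H]2[C@]3(C)O[C@@H]3C[C@@H](OC(C)=O)[C@@]12C
F6 | step 23 | macrocyclic vinylcyclopropanecarboxylic acid | CCCC(=O)O[C@H]1CC/C(C)=C\[C@H]2C(C)(C(=O)O)/C2=C/[C@@H]2[C@]3(C)O[C@@H]3C[C@@H](OC(C)=O)[C@@]12C
F7 | step 22 | open-chain β-alkylidene-γ-vinyl lactone (either C17 epimer) | C=C(C)CC[C@H](OC(=O)CCC)[C@@]1(C)[C@H](/C=C3/C(C)C(=O)O[C@@H]3C=C)[C@]2(C)O[C@@H]2C[C@H]1OC(C)=O
F8 | step 22 | open-chain (7R)-γ-vinyl butenolide | C=C(C)CC[C@H](OC(=O)CCC)[C@@]1(C)[C@H](CC3=C(C)C(=O)O[C@@H]3C=C)[C@]2(C)O[C@@H]2C[C@H]1OC(C)=O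
F9 | step 11 | C9 propargylic methyl carbonate of 14 | COc1ccc(COC[C@@]2(C)[C@H]([C@H](OC(=O)OC)C#CCO[Si](C)(C)C(C)(C)C)[C@]3(C)O[C@@H]3C[C@H]2OC(C)=O)cc1
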